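**Retrosynthetic overview**
- The depside ester bond (ring B C4–O to the ring A acyl carbon) is cut first. This gives phenol 12 (ring B as its benzyl ester) and acid chloride 22 (ring A, 2'-O-benzyl). The side-chain ketone of 22 is held as a dioxolane so that it cannot enol-lactonise onto the carboxyl group.
- The strategy rests on the contiguous triad of ring B: pentyl at C6, carboxyl at C1 and methoxy at C2, with oxygen at C4. The C6–pentyl and C1–CO2H bonds are made in one flask across the C1≡C6 triple bond of a 3-methoxy-5-silyloxybenzyne. The aryne is generated from fluoroarene 3 by pentyllithium 5, and the adduct is quenched with CO2 6.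
- In ring A, the bond between the benzylic CH2 on C6' and the ketone carbonyl carbon comes from lateral lithiation of the orsellinate-derived toluate 15 and acylation with Weinreb amide 16.
- Both benzene rings are bought intact, so no ring of the target is formed in the route. The dioxolane is only a temporary ring.

Key step: step 3

Remark: the target has no stereocentre. Ring B is numbered from the carbon that bears the carboxyl group (OMe at C2, depside oxygen at C4, pentyl at C6). Ring A is numbered likewise with primes (OH at C2', OMe at C4', 2-oxopentyl at C6'). Compounds 1, 2, 4, 6, 13 and 16 are assumed to be purchasable.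

**Step 1**
Reactants: 1 3-fluoro-5-methoxyphenol; 2 triisopropylsilyl chloride
Product: 3 (3-fluoro-5-methoxyphenoxy)triisopropylsilane
Conditions: TIPSCl (1.1 equiv), imidazole (2 equiv), DMF, rt
Reagents that add atoms: triisopropylsilyl chloride (2), CC(C)[Si](Cl)(C(C)C)C(C)C
Why: Imidazole-promoted O-silylation of a phenol should give a silyl ether that resists alkyllithiums and shields both ring positions next to it.

**Step 2**
Reactants: 4 1-chloropentane
Product: 5 pentyllithium (hexane solution, filtered and titrated)
Conditions: Li metal (2.2 equiv, ca. 1% Na), hexane, reflux, Ar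
Reagents that add atoms: lithium metal, [Li]
Why: Reductive lithiation of a primary alkyl chloride by lithium in a hydrocarbon is the standard preparation of n-alkyllithium solutions, and the chloride keeps Wurtz coupling low.

**Step 3**
Reactants: 3 (3-fluoro-5-methoxyphenoxy)triisopropylsilane; 5 pentyllithium; 6 carbon dioxide
Product: 10 2-methoxy-6-pentyl-4-(triisopropylsilyloxy)benzoic acid, via lithiated fluoroarene 7 (not isolated), via aryne 8 (not isolated), via pentylated aryllithium 9 (not isolated)
Conditions: 5 (3.5 equiv), THF–hexane, −78 °C, 1.5 h; then → −10 °C, 1 h; cannulate onto excess solid CO2 in Et2O, −78 °C → rt; cold 1 M HCl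
Reagents that add atoms: pentyllithium (5), [Li]CCCCC; carbon dioxide (6), O=C=O
Why: Directed ortho-lithiation comes first: at −78 °C one equivalent of 5 removes the ring proton flanked by F and OMe, which is the most acidic one and the only one not shielded by the bulky, poorly coordinating silyloxy group, to give 7. On warming, 7 loses LiF in an E1cB-type elimination and gives aryne 8, whose triple bond joins the future C1 and C6 of ring B. The excess of 5 carbolithiates 8 at the aryne carbon far from OMe (future C6), because the inductively withdrawing methoxy group distorts the triple bond so that negative charge builds on the carbon beside it, where lithium is also held by the oxygen, and this gives 9; the more distant 5-silyloxy group exerts only a weak opposing bias. Aryllithium 9 is then carboxylated at the future C1, so two skeletal bonds form in one flask while the C4 oxygen is carried through untouched. The closest known reaction type is alkyllithium-induced aryne formation from 3-haloanisoles followed by carbolithiation and electrophilic quench, which leads to 2-alkyl-6-methoxybenzoic acids. No ring is closed and no stereocentre is made; the selectivities needed are the site of lithiation, the direction of addition and capture of 8 by alkyl- rather than aryllithium, and they are secured by the F/OMe pair, the 3-methoxy group and the excess of 5, respectively.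

**Step 4**
Reactants: 10 2-methoxy-6-pentyl-4-(triisopropylsilyloxy)benzoic acid
Product: 11 benzyl 2-methoxy-6-pentyl-4-(triisopropylsilyloxy)benzoate
Conditions: BnBr (1.2 equiv), KHCO3 (1.5 equiv), DMF, rt
Reagents that add atoms: benzyl bromide, BrCc1ccccc1
Why: SN2 O-alkylation of the carboxylate avoids attack at the hindered carbonyl, and the weak base ionises only the acid and leaves the aryl silyl ether alone.

**Step 5**
Reactants: 11 benzyl 2-methoxy-6-pentyl-4-(triisopropylsilyloxy)benzoate
Product: 12 benzyl 4-hydroxy-2-methoxy-6-pentylbenzoate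
Conditions: Bu4NF (1.1 equiv), AcOH (1.1 equiv), THF, 0 °C
Reagents that add atoms: none
Why: Fluoride-induced desilylation is driven by the strong Si–F bond, and the acetic acid buffer protonates the phenoxide so that the hindered benzyl ester is not touched.

**Step 6**
Reactants: 13 methyl 2,4-dihydroxy-6-methylbenzoate (methyl orsellinate)
Product: 14 methyl 2-hydroxy-4-methoxy-6-methylbenzoate
Conditions: MeI (1.05 equiv), K2CO3 (1.1 equiv), acetone, reflux
Reagents that add atoms: iodomethane, CI
Why: In this Williamson ether synthesis the 2-OH is tied up in a hydrogen bond to the ester carbonyl, so one equivalent of iodomethane should alkylate the free 4-OH selectively.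

**Step 7**
Reactants: 14 methyl 2-hydroxy-4-methoxy-6-methylbenzoate
Product: 15 methyl 2-(benzyloxy)-4-methoxy-6-methylbenzoate
Conditions: BnBr (1.5 equiv), K2CO3 (2 equiv), DMF, 60 °C
Reagents that add atoms: benzyl bromide, BrCc1ccccc1
Why: Williamson benzylation of the remaining chelated phenol is forced by excess reagent in a dipolar aprotic solvent with gentle heating.

**Step 8**
Reactants: 15 methyl 2-(benzyloxy)-4-methoxy-6-methylbenzoate; 16 N-methoxy-N-methylbutanamide
Product: 19 methyl 2-(benzyloxy)-4-methoxy-6-(2-oxopentyl)benzoate, via benzylic lithium species 17 (not isolated), via tetrahedral lithium adduct 18 (not isolated)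
Conditions: LDA (1.3 equiv), THF, −78 °C; 16 (1.5 equiv), −78 °C; AcOH in THF, −78 °C → rt
Reagents that add atoms: N-methoxy-N-methylbutanamide (16), CCCC(=O)N(C)OC
Why: Lateral lithiation of an ortho-toluate followed by Weinreb ketone synthesis should stop at the ketone, because adduct 18 survives until the cold acidic quench, which also prevents base-induced closure onto the neighbouring ester.

**Step 9**
Reactants: 19 methyl 2-(benzyloxy)-4-methoxy-6-(2-oxopentyl)benzoate
Product: 20 methyl 2-(benzyloxy)-4-methoxy-6-[(2-propyl-1,3-dioxolan-2-yl)methyl]benzoate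
Conditions: (TMSOCH2)2 (2.5 equiv), TMSOTf (0.1 equiv), CH2Cl2, −78 → −20 °C; pyridine quench
Reagents that add atoms: 1,2-bis(trimethylsilyloxy)ethane, C[Si](C)(C)OCCO[Si](C)(C)C
Why: Noyori ketalisation runs cold and aprotic and is driven by siloxane formation, so the hot protic acid that would enol-lactonise the keto ester is avoided.

**Step 10**
Reactants: 20 methyl 2-(benzyloxy)-4-methoxy-6-[(2-propyl-1,3-dioxolan-2-yl)methyl]benzoate
Product: 21 2-(benzyloxy)-4-methoxy-6-[(2-propyl-1,3-dioxolan-2-yl)methyl]benzoic acid
Conditions: KOH (10 equiv), DMSO–H2O (4:1), 90 °C; cold 1 M KHSO4 to pH 4 under EtOAc, 0 °C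
Reagents that add atoms: potassium hydroxide, [K+].[OH-]
Why: Saponification of the doubly ortho-substituted benzoate needs poorly solvated hydroxide in hot aqueous DMSO, conditions that leave ketal and ethers untouched, and the cold two-phase acidification spares the ketal.

**Step 11**
Reactants: 21 2-(benzyloxy)-4-methoxy-6-[(2-propyl-1,3-dioxolan-2-yl)methyl]benzoic acid
Product: 22 2-(benzyloxy)-4-methoxy-6-[(2-propyl-1,3-dioxolan-2-yl)methyl]benzoyl chloride (concentrated and used crude)
Conditions: 1-chloro-N,N,2-trimethylprop-1-en-1-amine (1.05 equiv), CH2Cl2, 0 °C → rt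
Reagents that add atoms: 1-chloro-N,N,2-trimethylprop-1-en-1-amine (Ghosez reagent), CC(C)=C(Cl)N(C)C
Why: Acid chloride formation with the Ghosez reagent releases no HCl, so the acid-labile dioxolane should survive.

**Step 12**
Reactants: 22 2-(benzyloxy)-4-methoxy-6-[(2-propyl-1,3-dioxolan-2-yl)methyl]benzoyl chloride; 12 benzyl 4-hydroxy-2-methoxy-6-pentylbenzoate
Product: 23 benzyl 4-({2-(benzyloxy)-4-methoxy-6-[(2-propyl-1,3-dioxolan-2-yl)methyl]benzoyl}oxy)-2-methoxy-6-pentylbenzoate
Conditions: 22 (1.2 equiv), Et3N (2 equiv), DMAP (0.2 equiv), CH2Cl2, 0 °C → rt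
Reagents that add atoms: none
Why: DMAP-catalysed O-acylation of a phenol by an acid chloride forms the depside ester, and the 4-OH of 12 is the only nucleophilic site in either partner.

**Step 13**
Reactants: 23 benzyl 4-({2-(benzyloxy)-4-methoxy-6-[(2-propyl-1,3-dioxolan-2-yl)methyl]benzoyl}oxy)-2-methoxy-6-pentylbenzoate
Product: 24 benzyl 4-{[2-(benzyloxy)-4-methoxy-6-(2-oxopentyl)benzoyl]oxy}-2-methoxy-6-pentylbenzoate
Conditions: THF–1 M aq. HCl (3:1), rt; NaHCO3 wash as soon as 23 is consumed
Reagents that add atoms: water, O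
Why: Acid-catalysed ketal hydrolysis of a dialkyl ketone dioxolane passes through an oxocarbenium ion and should be much faster at room temperature than hydrolysis of the hindered aryl and benzyl esters.

**Step 14**
Reactants: 24 benzyl 4-{[2-(benzyloxy)-4-methoxy-6-(2-oxopentyl)benzoyl]oxy}-2-methoxy-6-pentylbenzoate
Product: 25 4-{[2-hydroxy-4-methoxy-6-(2-oxopentyl)benzoyl]oxy}-2-methoxy-6-pentylbenzoic acid (target)
Conditions: H2 (1 atm), 10% Pd/C, EtOAc, rt
Reagents that add atoms: none
Why: Catalytic hydrogenolysis cleaves the benzyl ester and the benzyl ether together, while the aryl ester, the aliphatic ketone and the arenes are not reduced at atmospheric pressure.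

**Compound list**
1 | 3-fluoro-5-methoxyphenol | COc1cc(O)cc(F)c1 | starting material
2 | triisopropylsilyl chloride | CC(C)[Si](Cl)(C(C)C)C(C)C | starting material
3 | (3-fluoro-5-methoxyphenoxy)triisopropylsilane | COc1cc(F)cc(O[Si](C(C)C)(C(C)C)C(C)C)c1 | intermediate
4 | 1-chloropentane | CCCCCCl | starting material
5 | pentyllithium | [Li]CCCCC | intermediate
6 | carbon dioxide | O=C=O | starting material
7 | [2-fluoro-6-methoxy-4-(triisopropylsilyloxy)phenyl]lithium | COc1cc(O[Si](C(C)C)(C(C)C)C(C)C)cc(F)c1[Li] | intermediate (not isolated)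
8 | 3-methoxy-5-(triisopropylsilyloxy)benzyne | COC1=CC(O[Si](C(C)C)(C(C)C)C(C)C)=CC#C1 | intermediate (not isolated)
9 | [2-methoxy-6-pentyl-4-(triisopropylsilyloxy)phenyl]lithium | CCCCCc1cc(O[Si](C(C)C)(C(C)C)C(C)C)cc(OC)c1[Li] | intermediate (not isolated)
10 | 2-methoxy-6-pentyl-4-(triisopropylsilyloxy)benzoic acid | CCCCCc1cc(O[Si](C(C)C)(C(C)C)C(C)C)cc(OC)c1C(=O)O | intermediate
11 | benzyl 2-methoxy-6-pentyl-4-(triisopropylsilyloxy)benzoate | CCCCCc1cc(O[Si](C(C)C)(C(C)C)C(C)C)cc(OC)c1C(=O)OCc1ccccc1 | intermediate
12 | benzyl 4-hydroxy-2-methoxy-6-pentylbenzoate | CCCCCc1cc(O)cc(OC)c1C(=O)OCc1ccccc1 | intermediate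
13 | methyl 2,4-dihydroxy-6-methylbenzoate | COC(=O)c1c(C)cc(O)cc1O | starting material
14 | methyl 2-hydroxy-4-methoxy-6-methylbenzoate | COC(=O)c1c(C)cc(OC)cc1O | intermediate
15 | methyl 2-(benzyloxy)-4-methoxy-6-methylbenzoate | COC(=O)c1c(C)cc(OC)cc1OCc1ccccc1 | intermediate
16 | N-methoxy-N-methylbutanamide | CCCC(=O)N(C)OC | starting material
17 | {[3-(benzyloxy)-5-methoxy-2-(methoxycarbonyl)phenyl]methyl}lithium | [Li]Cc1cc(OC)cc(OCc2ccccc2)c1C(=O)OC | intermediate (not isolated)
18 | lithium alkoxide adduct of 17 to the carbonyl group of 16 | CCCC(O[Li])(Cc1cc(OC)cc(OCc2ccccc2)c1C(=O)OC)N(C)OC | intermediate (not isolated)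
19 | methyl 2-(benzyloxy)-4-methoxy-6-(2-oxopentyl)benzoate | CCCC(=O)Cc1cc(OC)cc(OCc2ccccc2)c1C(=O)OC | intermediate
20 | methyl 2-(benzyloxy)-4-methoxy-6-[(2-propyl-1,3-dioxolan-2-yl)methyl]benzoate | CCCC1(Cc2cc(OC)cc(OCc3ccccc3)c2C(=O)OC)OCCO1 | intermediate
21 | 2-(benzyloxy)-4-methoxy-6-[(2-propyl-1,3-dioxolan-2-yl)methyl]benzoic acid | CCCC1(Cc2cc(OC)cc(OCc3ccccc3)c2C(=O)O)OCCO1 | intermediate
22 | 2-(benzyloxy)-4-methoxy-6-[(2-propyl-1,3-dioxolan-2-yl)methyl]benzoyl chloride | CCCC1(Cc2cc(OC)cc(OCc3ccccc3)c2C(=O)Cl)OCCO1 | intermediate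
23 | benzyl 4-({2-(benzyloxy)-4-methoxy-6-[(2-propyl-1,3-dioxolan-2-yl)methyl]benzoyl}oxy)-2-methoxy-6-pentylbenzoate | CCCCCc1cc(OC(=O)c2c(OCc3ccccc3)cc(OC)cc2CC2(CCC)OCCO2)cc(OC)c1C(=O)OCc1ccccc1 | intermediate
24 | benzyl 4-{[2-(benzyloxy)-4-methoxy-6-(2-oxopentyl)benzoyl]oxy}-2-methoxy-6-pentylbenzoate | CCCCCc1cc(OC(=O)c2c(OCc3ccccc3)cc(OC)cc2CC(=O)CCC)cc(OC)c1C(=O)OCc1ccccc1 | intermediate
25 | 4-{[2-hydroxy-4-methoxy-6-(2-oxopentyl)benzoyl]oxy}-2-methoxy-6-pentylbenzoic acid | CCCCCc1cc(OC(=O)c2c(O)cc(OC)cc2CC(=O)CCC)cc(OC)c1C(=O)O | target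

**Step count**
- Total step count: 14.
- Longest linear sequence: 9 steps (steps 6–14, from 13).
- The ring B branch reaches the target in 7 steps (1 or 2, then 3, 4, 5, 12, 13, 14).

**Steps most likely to fail**

**Step 3.**
- Three processes could go wrong. Deprotonation may occur next to the silyloxy group, which would turn the aryne the other way round. The aryne may be captured by the aryllithiums present instead of by pentyllithium (self-arylation). The adduct aryllithium may be protonated by the solvent before the CO2 quench.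
- The fallback sets out from 3 and comes back at 10. It makes the two C–C bonds separately and avoids the aryne.
- Compound 3 is lithiated with one equivalent of 5 in THF at −78 °C and carboxylated at that temperature, before LiF can be lost. This gives 2-fluoro-6-methoxy-4-(triisopropylsilyloxy)benzoic acid F1.
- F1 is then treated with 5 (2.5 equiv) in THF from −78 to 0 °C. The first equivalent forms the lithium carboxylate. The second displaces the ortho-fluoride by carboxylate-assisted addition–elimination, the known SNAr of unprotected 2-fluorobenzoic acids with organolithiums. Acidification gives 10.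
- The position of the pentyl group is then fixed by the position of the fluorine, not by the polarity of an aryne.

**Step 12.**
- Acyl transfer at the doubly ortho-substituted carbonyl may be slow. During that time a dioxolane oxygen can attack the acyl chloride carbon, and this neighbouring-group participation would open the ketal and lead to lactonisation.
- The fallback sets out from 21 and comes back at 25. It uses a smaller, chelated acyl donor and no acid chloride.
- Hydrogenolysis of 21 (H2, Pd/C, EtOAc) gives 2-hydroxy-4-methoxy-6-[(2-propyl-1,3-dioxolan-2-yl)methyl]benzoic acid F2.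
- F2 is condensed with 12 by N,N'-dicyclohexylcarbodiimide in toluene at rt. This is the classical carbodiimide condensation of ortho-hydroxybenzoic acids with phenols, in which the hydrogen-bonded 2'-OH is not acylated. The product is benzyl 4-({2-hydroxy-4-methoxy-6-[(2-propyl-1,3-dioxolan-2-yl)methyl]benzoyl}oxy)-2-methoxy-6-pentylbenzoate F3.
- Ketal hydrolysis (THF–1 M HCl, rt) gives benzyl 4-{[2-hydroxy-4-methoxy-6-(2-oxopentyl)benzoyl]oxy}-2-methoxy-6-pentylbenzoate F4. Hydrogenolysis of its benzyl ester gives 25.

**Step 13.**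
- Under acid the freed ketone may enolise, and the enol oxygen may attack the adjacent aryl ester carbonyl and expel the ring B phenol. This enol-lactonisation would cleave the depside.
- The fallback sets out from 19 and comes back at 24. It replaces the oxygen ketal by a thioketal that is removed near neutrality.
- Compound 19 with ethane-1,2-dithiol and BF3·OEt2 in CH2Cl2 at 0 °C gives methyl 2-(benzyloxy)-4-methoxy-6-[(2-propyl-1,3-dithiolan-2-yl)methyl]benzoate F5.
- KOH in aqueous DMSO at 90 °C gives 2-(benzyloxy)-4-methoxy-6-[(2-propyl-1,3-dithiolan-2-yl)methyl]benzoic acid F6.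
- Oxalyl chloride with catalytic DMF gives 2-(benzyloxy)-4-methoxy-6-[(2-propyl-1,3-dithiolan-2-yl)methyl]benzoyl chloride F7.
- F7 acylates 12 (Et3N, DMAP, CH2Cl2) to give benzyl 4-({2-(benzyloxy)-4-methoxy-6-[(2-propyl-1,3-dithiolan-2-yl)methyl]benzoyl}oxy)-2-methoxy-6-pentylbenzoate F8.
- Alkylative hydrolysis of F8 (MeI, CaCO3, MeCN–H2O, 40 °C) releases 24 in a buffered medium. Compound 24 must be chromatographed free of sulfur compounds before step 14.

**Further compounds**
F1 | step 3 | 2-fluoro-6-methoxy-4-(triisopropylsilyloxy)benzoic acid | COc1cc(O[Si](C(C)C)(C(C)C)C(C)C)cc(F)c1C(=O)O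
F2 | step 12 | 2-hydroxy-4-methoxy-6-[(2-propyl-1,3-dioxolan-2-yl)methyl]benzoic acid | CCCC1(Cc2cc(OC)cc(O)c2C(=O)O)OCCO1
F3 | step 12 | benzyl 4-({2-hydroxy-4-methoxy-6-[(2-propyl-1,3-dioxolan-2-yl)methyl]benzoyl}oxy)-2-methoxy-6-pentylbenzoate | CCCCCc1cc(OC(=O)c2c(O)cc(OC)cc2CC2(CCC)OCCO2)cc(OC)c1C(=O)OCc1ccccc1
F4 | step 12 | benzyl 4-{[2-hydroxy-4-methoxy-6-(2-oxopentyl)benzoyl]oxy}-2-methoxy-6-pentylbenzoate | CCCCCc1cc(OC(=O)c2c(O)cc(OC)cc2CC(=O)CCC)cc(OC)c1C(=O)OCc1ccccc1
F5 | step 13 | methyl 2-(benzyloxy)-4-methoxy-6-[(2-propyl-1,3-dithiolan-2-yl)methyl]benzoate | CCCC1(Cc2cc(OC)cc(OCc3ccccc3)c2C(=O)OC)SCCS1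
F6 | step 13 | 2-(benzyloxy)-4-methoxy-6-[(2-propyl-1,3-dithiolan-2-yl)methyl]benzoic acid | CCCC1(Cc2cc(OC)cc(OCc3ccccc3)c2C(=O)O)SCCS1
F7 | step 13 | 2-(benzyloxy)-4-methoxy-6-[(2-propyl-1,3-dithiolan-2-yl)methyl]benzoyl chloride | CCCC1(Cc2cc(OC)cc(OCc3ccccc3)c2C(=O)Cl)SCCS1
F8 | step 13 | benzyl 4-({2-(benzyloxy)-4-methoxy-6-[(2-propyl-1,3-dithiolan-2-yl)methyl]benzoyl}oxy)-2-methoxy-6-pentylbenzoate | CCCCCc1cc(OC(=O)c2c(OCc3ccccc3)cc(OC)cc2CC2(CCC)SCCS2)cc(OC)c1C(=O)OCc1ccccc1
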